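## The problem

CNP0306954.0 (20) is an achiral aromatic polyketide. Ring A (2,4-dihydroxy-6-propylphenyl) and ring B (2,4-dihydroxyphenyl with a CH2 group at C6) are joined through a ketone whose four ortho positions are all substituted. The CH2 group on ring B leads to C6 of a 4-hydroxy-2H-pyran-2-one. There is no stereocentre, so the task is one of connectivity, regiochemistry and functional-group tolerance.

The hindered benzophenone must be formed with the correct orientation on both resorcinol rings. The pyranone is the lactone of a 3,5-dioxo acid whose C5 carbonyl sits one CH2 away from ring B, next to the diaryl ketone. In open, enolisable form this chain can condense onto that ketone (through carbon to a naphthol, through oxygen to a 2-benzopyrylium), decarboxylate, or cyclise in the wrong sense. The free phenols are oxidation-prone and the hydroxypyranone is opened by hydroxide, so both should appear late.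

The enabling feature is that pyranone C6, C5 and C4, with the oxygen on C4, form a 1,3-dioxygenated three-carbon unit flanked by two CH2 groups (the benzylic one on C6, and C3 on C4). This is the substitution pattern of a 3,5-disubstituted 1,2-oxazole, which a nitrile oxide and a terminal alkyne assemble and which opens later under reducing, non-basic conditions.

## Retrosynthesis

**20 to 19.** The four aryl O–CH3 bonds are cut last. Methyl ethers are preferred to benzyl or acetal groups because they survive Friedel–Crafts acylation, hydride, the oxidant of the key step, hydrogenation and strong acid. Precursor 19 has no free phenol. The forward step asks for Lewis-acid ether cleavage that leaves the hydroxypyranone, a vinylogous acid, untouched.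

**19 to 17.** The lactone O1–C2 bond is cut, giving tert-butyl 3,5-dioxo ester 17, which closes through dioxo acid 18. The neighbouring cut, joining a preformed pyranone to ring B through the benzylic carbon, would need a strongly basic pyranone anion next to the diaryl ketone. The tert-butyl ester lets ester cleavage and lactonisation run in one acidic operation. The forward step asks that lactonisation outrun decarboxylation of 18.

**17 to 15.** The 1,3-diketone is masked as isoxazole 15 and released through enaminone 16 by N–O cleavage and hydrolysis. The neighbouring cut, acylation of an acetoacetate dianion by ester 9, reaches 17 in one step. It is strongly basic, however, and places a triketide anion beside the ketone it can attack. In 15 the C5 carbonyl of 17 is stored as C=N, the C3 carbonyl as an enol-type C–O, and the carbon between them is part of an aromatic ring and not nucleophilic. The forward step asks for reduction selective for the N–O bond and hydrolysis that spares the tert-butyl ester.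

**15 to 11 and 13 (key cut).** The isoxazole C3–C4 and C5–O bonds are cut; they are pyranone C6–C5 and C4–O. This gives nitrile oxide 14, generated from aldoxime 11, and tert-butyl but-3-ynoate 13. The inverse pairing, an ortho-propargylated benzophenone with an ester-bearing nitrile oxide, leads to the same diketone but has no simple source for the alkyne partner. The precursors are an arylacetaldehyde derivative and a four-carbon ester. The forward step asks for 3,5-regiochemistry, no furoxan formation, and no isomerisation of the base-sensitive alkyne.

**11 to 10 to 9.** Oxime 11 comes from aldehyde 10, and 10 from methyl ester 9, by functional-group changes only. The forward steps ask that hydride and hydroxylamine react at the unhindered side-chain carbonyl and leave the tetra-ortho-substituted ketone alone.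

**9 to 5 and 7.** The ring B–carbonyl bond is cut, giving acid 5 as acyl donor (through mixed anhydride 8) and arylacetate 7 as nucleophile. Cutting the ring A–carbonyl bond instead would need a ring B homophthalic acid whose two carboxyl groups must be told apart. Both fragments are simple resorcinol dimethyl ethers. The forward step asks for acylation of 7 at C2, para to one methoxy group and ortho to the other.

**5, 7 and 13 to starting materials.** Acid 5 comes from aldehyde 4, made by formylation of dimethyl ether 2 through iminium salt 3; 2 comes from 5-propylbenzene-1,3-diol 1. Ester 7 comes from 3,5-dimethoxyphenylacetic acid 6, and alkyne 13 from but-3-ynoic acid 12. All are one-bond or functional-group steps on commercial compounds.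

## Roads not taken

**Alternative 1:** Both arenes would be cut back to a cross-conjugated diynone, 1-(tert-butyldimethylsilyloxy)deca-3,6-diyn-5-one A2. In the forward key step A2 takes up two equivalents of 1,1-dimethoxy-3-(trimethylsilyloxy)buta-1,3-diene A3 in successive (4+2) cycloadditions, each adduct aromatising by loss of an alcohol, to give benzophenone A1.

- Merits: both rings and the hindered ketone come from one acyclic precursor, no electrophilic substitution has to find its position, and the ketone is never made by attack at a crowded centre. The phenols emerge differentiated (para OH, ortho OMe). In these respects it is better than the chosen plan.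
- Weak points: after the first cycloaddition the remaining ynone is attached to an electron-rich, twisted aryl ketone and is a much poorer dienophile, so the mono-adduct may accumulate. A2 is a double Michael acceptor. A1 ends at an arylethanol silyl ether, so the entire pyranone still has to be attached by the same kind of endgame used here.
- Comparison: it replaces steps 1 to 5 by a diynone synthesis of similar length with a riskier central step. The chosen plan buys both rings ready-made and spends its key step on the pyranone, which is the real difficulty.

**Alternative 2:** Both aryl–carbonyl bonds and both aryl–alkyl bonds would be cut. In the forward key step two arynes released by fluoride from 3,5-dimethoxy-2-(trimethylsilyl)phenyl trifluoromethanesulfonate A5 insert in turn into the two C(=O)–C(alpha) bonds of 1-tert-butyl 5-methyl 2-ethyl-3-oxopentanedioate A6, giving benzophenone diester A4.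

- Merits: it is the shortest route on paper to the skeleton. A4 already carries the ring B CH2CO2Me arm of ester 9, and the known preference for attack distal to a methoxy group gives the right orientation on both rings.
- Weak points: two insertions must occur in a defined order on an unsymmetrical substrate, with over-insertion and alpha-arylation as competitors. The second insertion passes through a four-membered alkoxide at a ketone already flanked by a 2,6-disubstituted ring. The ethyl-branched ester arm must then be degraded to propyl by decarboxylating a plain arylacetic acid, which needs a radical method. The pyranone is not addressed.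
- Comparison: if the double insertion worked it would save about three steps before ester 9. The chosen plan sets against this single-bond constructions with predictable regiochemistry.

**Alternative 3:** Ring B would be cut at C1'–C6' back to a polyketone stored as 2-[2-(2,4-dimethoxy-6-propylphenyl)-2-oxoethyl]-6-methyl-4H-pyran-4-one A8. In the forward key step hydroxide opens A8 to the enolised tetraketone, whose CH2 next to the aryl ketone adds to the terminal acetyl carbonyl and dehydrates, giving benzophenone A7.

- Merits: it is biomimetic, it builds ring B and the hindered ketone without a Friedel–Crafts step, and it leaves the ring B hydroxyls distinguishable from the ring A methyl ethers. It is the more elegant arene construction.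
- Weak points: A7 carries a methyl group where the target needs CH2–pyranone. The methyl must be functionalised on an electron-rich ring (ring halogenation competes with benzylic halogenation, and lateral deprotonation competes with attack on the ketone), and the triketide must still be built. The tetraketone can also fold in other ways.
- Comparison: the hardest part is moved to the end. The chosen plan carries the benzylic carbon from the start as the CH2 of arylacetic acid 6 and makes both bonds of the triketide mask in one step.

Key step: step 9

Assumption: oxime 11 is drawn as the E isomer, and any Z isomer formed with it gives the same nitrile oxide 14; dioxo compounds 17 and 18 are written as keto forms although they will be largely enolised.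

## Route

Step 1
Reactants: 1 5-propylbenzene-1,3-diol
Product: 2 1,3-dimethoxy-5-propylbenzene
Conditions: Me2SO4, K2CO3, acetone, reflux
Reagents that add atoms: dimethyl sulfate, COS(=O)(=O)OC
Why: Williamson-type O-methylation of both phenols; dimethyl sulfate with K2CO3 in acetone is the standard method for resorcinols and keeps C-alkylation low.

Step 2
Reactants: 2 1,3-dimethoxy-5-propylbenzene
Product: 4 2,4-dimethoxy-6-propylbenzaldehyde, via iminium chloride 3 (not isolated)
Conditions: POCl3, DMF, 0 °C to 70 °C; then ice-water
Reagents that add atoms: N,N-dimethylformamide, CN(C)C=O (formyl carbon, and the dimethyliminium group of 3); water, O (aldehyde oxygen); POCl3, O=P(Cl)(Cl)Cl (chloride counter-ion of 3 only)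
Why: Vilsmeier–Haack formylation; the position between one methoxy group and the propyl chain is para to the other methoxy group and less crowded than the position between both, so the 2,4-dimethoxy-6-alkyl aldehyde should predominate as it does for the methyl homologue, and the minor isomer is removed on purification.

Step 3
Reactants: 4 2,4-dimethoxy-6-propylbenzaldehyde
Product: 5 2,4-dimethoxy-6-propylbenzoic acid
Conditions: NaClO2, NaH2PO4, 2-methyl-2-butene, tBuOH/H2O, rt
Reagents that add atoms: sodium chlorite, [Na+].[O-]Cl=O
Why: Pinnick oxidation of an aromatic aldehyde; the alkene scavenger intercepts hypochlorous acid before it can chlorinate the electron-rich ring.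

Step 4
Reactants: 6 3,5-dimethoxyphenylacetic acid
Product: 7 methyl 2-(3,5-dimethoxyphenyl)acetate
Conditions: MeOH, H2SO4 (cat.), reflux
Reagents that add atoms: methanol, CO
Why: Fischer esterification of an unhindered arylacetic acid.

Step 5
Reactants: 5 2,4-dimethoxy-6-propylbenzoic acid; 7 methyl 2-(3,5-dimethoxyphenyl)acetate
Product: 9 methyl 2-[2-(2,4-dimethoxy-6-propylbenzoyl)-3,5-dimethoxyphenyl]acetate, via mixed anhydride 8 (not isolated)
Conditions: 5, TFAA, CH2Cl2, 0 °C; then 7, H3PO4 (cat.), rt
Reagents that add atoms: trifluoroacetic anhydride, O=C(OC(=O)C(F)(F)F)C(F)(F)F (trifluoroacetyl group of intermediate 8 only; none of its atoms remain in 9)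
Why: Friedel–Crafts acylation through the mixed trifluoroacetic anhydride; the 2,6-disubstituted aroyl group ionises readily to a linear acylium ion, which should attack 7 at C2 (para to one methoxy, ortho to the other), the usual site for 3,5-dimethoxyphenylacetates, while the ring of 5 is deactivated by its own acyl group.

Step 6
Reactants: 9 methyl 2-[2-(2,4-dimethoxy-6-propylbenzoyl)-3,5-dimethoxyphenyl]acetate
Product: 10 2-[2-(2,4-dimethoxy-6-propylbenzoyl)-3,5-dimethoxyphenyl]acetaldehyde
Conditions: iBu2AlH (1.1 equiv), CH2Cl2, −78 °C; aq. potassium sodium tartrate; used crude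
Reagents that add atoms: none
Why: Partial reduction of an ester by DIBAL-H through an aluminium hemiacetal that is stable at −78 °C; the diaryl ketone is shielded by four ortho substituents and deactivated by ortho and para methoxy groups, so it should not compete.

Step 7
Reactants: 10 2-[2-(2,4-dimethoxy-6-propylbenzoyl)-3,5-dimethoxyphenyl]acetaldehyde
Product: 11 (E)-2-[2-(2,4-dimethoxy-6-propylbenzoyl)-3,5-dimethoxyphenyl]acetaldehyde oxime
Conditions: NH2OH·HCl, NaOAc, EtOH/H2O, 0 °C to rt
Reagents that add atoms: hydroxylamine hydrochloride, NO.Cl
Why: Oxime condensation at the unhindered aldehyde under buffered, cold conditions; the hindered ketone should not condense, and oxime geometry does not matter for the next step.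

Step 8
Reactants: 12 but-3-ynoic acid
Product: 13 tert-butyl but-3-ynoate
Conditions: isobutene, H2SO4 (cat.), CH2Cl2, sealed vessel, rt
Reagents that add atoms: 2-methylpropene (isobutene), CC(C)=C
Why: Acid-catalysed addition of the carboxylic acid to isobutene; no base is present, so the propargylic ester should not isomerise to the allenoate.

Step 9
Reactants: 11 (E)-2-[2-(2,4-dimethoxy-6-propylbenzoyl)-3,5-dimethoxyphenyl]acetaldehyde oxime; 13 tert-butyl but-3-ynoate
Product: 15 tert-butyl 2-{3-[2-(2,4-dimethoxy-6-propylbenzoyl)-3,5-dimethoxybenzyl]-1,2-oxazol-5-yl}acetate, via nitrile oxide 14 (not isolated)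
Conditions: PhI(OAc)2 (1.2 equiv, portionwise), 13 (3 equiv), TFA (cat.), MeOH, 0 °C to rt
Reagents that add atoms: none
Why: PhI(OAc)2 exchanges a ligand for the oxime and fragments to iodobenzene, acetic acid and nitrile oxide 14, which is formed slowly and stays dilute. 14 adds to the terminal alkyne of 13 in a concerted, asynchronous (3+2) cycloaddition, the closest known type being the nitrile oxide–alkyne route to 3,5-disubstituted isoxazoles. The one ring is closed intermolecularly by two new bonds: the nitrile oxide carbon joins the unsubstituted alkyne terminus (pyranone C5–C6) and the oxygen joins the substituted carbon (pyranone C4–O), giving the aromatic 1,2-oxazole directly. No stereocentre is formed. The step needs 3,5- over 3,4-regioselectivity, which the terminal alkyne secures because steric and frontier-orbital preferences both place its substituent at C5. It also needs chemoselectivity against furoxan formation, allenoate formation and ring halogenation, answered in turn by slow oxidant addition with excess 13, the base-free medium and a halogen-free oxidant. The tetra-ortho-substituted diaryl ketone is too hindered to act as a dipolarophile.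

Step 10
Reactants: 15 tert-butyl 2-{3-[2-(2,4-dimethoxy-6-propylbenzoyl)-3,5-dimethoxybenzyl]-1,2-oxazol-5-yl}acetate
Product: 17 tert-butyl 6-[2-(2,4-dimethoxy-6-propylbenzoyl)-3,5-dimethoxyphenyl]-3,5-dioxohexanoate, via enaminone 16 (not isolated)
Conditions: H2 (1 atm), Raney Ni, EtOH, rt; filter; then 1 M aq. HCl, THF, rt
Reagents that add atoms: water, O (oxygen of the C5 ketone)
Why: Hydrogenolysis of the isoxazole N–O bond gives the beta-amino enone, and dilute acid hydrolyses this primary vinylogous amide to the 1,3-diketone; the bulky tert-butyl ester slows N-acylation to the pyridone and survives dilute acid, and the oxygen on C3 is the one placed in step 9.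

Step 11
Reactants: 17 tert-butyl 6-[2-(2,4-dimethoxy-6-propylbenzoyl)-3,5-dimethoxyphenyl]-3,5-dioxohexanoate
Product: 19 6-[2-(2,4-dimethoxy-6-propylbenzoyl)-3,5-dimethoxybenzyl]-4-hydroxy-2H-pyran-2-one, via dioxo acid 18 (not isolated)
Conditions: TFA, TFAA, CH2Cl2, 0 °C to rt
Reagents that add atoms: none
Why: Acidic cleavage of the tert-butyl ester followed by lactonisation of the activated acid through the C5 enol oxygen (six-membered acyl substitution), the standard route from tert-butyl 3,5-dioxoalkanoates to 4-hydroxy-2-pyranones; activation by the anhydride should make ring closure faster than decarboxylation, and any oxygen closure onto the diaryl ketone is reversible whereas lactonisation is not.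

Step 12
Reactants: 19 6-[2-(2,4-dimethoxy-6-propylbenzoyl)-3,5-dimethoxybenzyl]-4-hydroxy-2H-pyran-2-one
Product: 20 6-[2-(2,4-dihydroxy-6-propylbenzoyl)-3,5-dihydroxybenzyl]-4-hydroxy-2H-pyran-2-one (CNP0306954.0)
Conditions: BBr3 (10 equiv), CH2Cl2, −78 °C to rt; then H2O
Reagents that add atoms: none
Why: Lewis-acid cleavage of aryl methyl ethers; the two methoxy groups ortho to the ketone are assisted by chelation and the para ones need the excess reagent, while the hydroxypyranone is a vinylogous acid that should only be complexed and released on hydrolysis.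

## Compound list

1 | 5-propylbenzene-1,3-diol | CCCc1cc(O)cc(O)c1 | starting material
2 | 1,3-dimethoxy-5-propylbenzene | CCCc1cc(OC)cc(OC)c1 | intermediate
3 | N-[(2,4-dimethoxy-6-propylphenyl)methylidene]-N-methylmethanaminium chloride | CCCc1cc(OC)cc(OC)c1C=[N+](C)C.[Cl-] | intermediate (not isolated)
4 | 2,4-dimethoxy-6-propylbenzaldehyde | CCCc1cc(OC)cc(OC)c1C=O | intermediate
5 | 2,4-dimethoxy-6-propylbenzoic acid | CCCc1cc(OC)cc(OC)c1C(=O)O | intermediate
6 | 3,5-dimethoxyphenylacetic acid | COc1cc(CC(=O)O)cc(OC)c1 | starting material
7 | methyl 2-(3,5-dimethoxyphenyl)acetate | COC(=O)Cc1cc(OC)cc(OC)c1 | intermediate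
8 | 2,4-dimethoxy-6-propylbenzoic trifluoroacetic anhydride | CCCc1cc(OC)cc(OC)c1C(=O)OC(=O)C(F)(F)F | intermediate (not isolated)
9 | methyl 2-[2-(2,4-dimethoxy-6-propylbenzoyl)-3,5-dimethoxyphenyl]acetate | CCCc1cc(OC)cc(OC)c1C(=O)c1c(OC)cc(OC)cc1CC(=O)OC | intermediate
10 | 2-[2-(2,4-dimethoxy-6-propylbenzoyl)-3,5-dimethoxyphenyl]acetaldehyde | CCCc1cc(OC)cc(OC)c1C(=O)c1c(OC)cc(OC)cc1CC=O | intermediate
11 | (E)-2-[2-(2,4-dimethoxy-6-propylbenzoyl)-3,5-dimethoxyphenyl]acetaldehyde oxime | CCCc1cc(OC)cc(OC)c1C(=O)c1c(OC)cc(OC)cc1C/C=N/O | intermediate
12 | but-3-ynoic acid | C#CCC(=O)O | starting material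
13 | tert-butyl but-3-ynoate | C#CCC(=O)OC(C)(C)C | intermediate
14 | 2-[2-(2,4-dimethoxy-6-propylbenzoyl)-3,5-dimethoxyphenyl]acetonitrile oxide | CCCc1cc(OC)cc(OC)c1C(=O)c1c(OC)cc(OC)cc1CC#[N+][O-] | intermediate (not isolated)
15 | tert-butyl 2-{3-[2-(2,4-dimethoxy-6-propylbenzoyl)-3,5-dimethoxybenzyl]-1,2-oxazol-5-yl}acetate | CCCc1cc(OC)cc(OC)c1C(=O)c1c(OC)cc(OC)cc1Cc1cc(CC(=O)OC(C)(C)C)on1 | intermediate
16 | tert-butyl (4Z)-5-amino-6-[2-(2,4-dimethoxy-6-propylbenzoyl)-3,5-dimethoxyphenyl]-3-oxohex-4-enoate | CCCc1cc(OC)cc(OC)c1C(=O)c1c(OC)cc(OC)cc1C/C(N)=C/C(=O)CC(=O)OC(C)(C)C | intermediate (not isolated)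
17 | tert-butyl 6-[2-(2,4-dimethoxy-6-propylbenzoyl)-3,5-dimethoxyphenyl]-3,5-dioxohexanoate | CCCc1cc(OC)cc(OC)c1C(=O)c1c(OC)cc(OC)cc1CC(=O)CC(=O)CC(=O)OC(C)(C)C | intermediate
18 | 6-[2-(2,4-dimethoxy-6-propylbenzoyl)-3,5-dimethoxyphenyl]-3,5-dioxohexanoic acid | CCCc1cc(OC)cc(OC)c1C(=O)c1c(OC)cc(OC)cc1CC(=O)CC(=O)CC(=O)O | intermediate (not isolated)
19 | 6-[2-(2,4-dimethoxy-6-propylbenzoyl)-3,5-dimethoxybenzyl]-4-hydroxy-2H-pyran-2-one | CCCc1cc(OC)cc(OC)c1C(=O)c1c(OC)cc(OC)cc1Cc1cc(O)cc(=O)o1 | intermediate
20 | 6-[2-(2,4-dihydroxy-6-propylbenzoyl)-3,5-dihydroxybenzyl]-4-hydroxy-2H-pyran-2-one (CNP0306954.0) | CCCc1cc(O)cc(O)c1C(=O)c1c(O)cc(O)cc1Cc1cc(O)cc(=O)o1 | target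

## Step count and risks

Total step count: 12. Longest linear sequence: 10 steps (steps 1, 2, 3, 5, 6, 7, 9, 10, 11 and 12, from 1).

**Step 9 (key step).** The nitrile oxide may dimerise to the furoxan faster than it adds to an unactivated terminal alkyne. The but-3-ynoate may isomerise to the allenoate, which reacts with a different regiochemical outcome. The oxidant may attack the dimethoxyarenes. The fallback sets out from oxime 11 and uses commercial but-3-yn-1-ol as dipolarophile; it cannot isomerise and can be used in large excess. The same oxidative cycloaddition should give 2-{3-[2-(2,4-dimethoxy-6-propylbenzoyl)-3,5-dimethoxybenzyl]-1,2-oxazol-5-yl}ethanol F1. Oxidation of the primary alcohol (TEMPO cat., PhI(OAc)2, MeCN/H2O) should give 2-{3-[2-(2,4-dimethoxy-6-propylbenzoyl)-3,5-dimethoxybenzyl]-1,2-oxazol-5-yl}acetic acid F2. Esterification with isobutene and catalytic H2SO4 comes back to the route at 15.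

**Step 7.** The oxime nitrogen, or the enol of aldehyde 10, may close onto the neighbouring diaryl ketone in a six-membered mode and dehydrate to an isoquinoline N-oxide or a 2-benzopyrylium species. Crowding slows this but the aromatic product is a thermodynamic sink. The fallback leaves out the oxime and the isoxazole. It sets out from ester 9, which acylates the dianion of tert-butyl acetoacetate (NaH, then nBuLi, THF, 0 °C) at its terminal carbon in a Claisen-type condensation, and comes back at 17. No new compound is made. This is shorter but strongly basic: the benzylic protons of 9 consume dianion and the triketide anion sits beside the ketone, which is why it is the fallback and not the plan.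

**Step 5.** The stabilised, hindered acylium ion may react sluggishly, attack C4 of 7 between the two methoxy groups, or acylate a second molecule of 5. The fallback forms the ketone by aryllithium addition instead. It sets out from ester 7 and aldehyde 4.
- LiAlH4 reduction of 7 gives 2-(3,5-dimethoxyphenyl)ethanol F3.
- NBS brominates para to a methoxy group to give 2-(2-bromo-3,5-dimethoxyphenyl)ethanol F4.
- nBuLi (2 equiv) followed by 4 gives racemic 2-{2-[(2,4-dimethoxy-6-propylphenyl)(hydroxy)methyl]-3,5-dimethoxyphenyl}ethanol F5.
- MnO2 oxidises the diaryl carbinol selectively to (2,4-dimethoxy-6-propylphenyl)[2-(2-hydroxyethyl)-4,6-dimethoxyphenyl]methanone F6.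
- Dess–Martin oxidation of the primary alcohol comes back to the route at 10.

**Step 6.** Over-reduction to the primary alcohol, enolisation of the arylacetate, or hydride addition to the ketone would lower the return of aldehyde. The fallback sets out from 9. Saponification (LiOH, THF/H2O) gives 2-[2-(2,4-dimethoxy-6-propylbenzoyl)-3,5-dimethoxyphenyl]acetic acid F7. Coupling with ethanethiol (EDC, DMAP) gives S-ethyl 2-[2-(2,4-dimethoxy-6-propylbenzoyl)-3,5-dimethoxyphenyl]ethanethioate F8. Fukuyama reduction (Et3SiH, Pd/C, acetone, rt) stops at the aldehyde and does not touch ketones; it comes back at 10.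

**Step 12.** Cleavage of the two para methoxy groups may stay incomplete, or the Lewis acid may promote condensation of pyranone C5 with the activated ketone before all ethers are gone. The fallback demethylates before the pyranone exists. It sets out from isoxazole 15.
- BBr3 in CH2Cl2 cleaves the four ethers and the tert-butyl ester to 2-{3-[2-(2,4-dihydroxy-6-propylbenzoyl)-3,5-dihydroxybenzyl]-1,2-oxazol-5-yl}acetic acid F9.
- F9 is esterified in the acidic methanol quench at reflux to methyl 2-{3-[2-(2,4-dihydroxy-6-propylbenzoyl)-3,5-dihydroxybenzyl]-1,2-oxazol-5-yl}acetate F10.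
- Hydrogenolysis (H2, Raney Ni) gives methyl (4Z)-5-amino-6-[2-(2,4-dihydroxy-6-propylbenzoyl)-3,5-dihydroxyphenyl]-3-oxohex-4-enoate F11.
- F11 is hydrolysed at once with dilute HCl to methyl 6-[2-(2,4-dihydroxy-6-propylbenzoyl)-3,5-dihydroxyphenyl]-3,5-dioxohexanoate F12.
- Lactonisation with excess DBU in toluene, the usual method for methyl 3,5-dioxoalkanoates, comes back at 20.

## Further compounds

F1 | step 9 | 2-{3-[2-(2,4-dimethoxy-6-propylbenzoyl)-3,5-dimethoxybenzyl]-1,2-oxazol-5-yl}ethanol | CCCc1cc(OC)cc(OC)c1C(=O)c1c(OC)cc(OC)cc1Cc1cc(CCO)on1
F2 | step 9 | 2-{3-[2-(2,4-dimethoxy-6-propylbenzoyl)-3,5-dimethoxybenzyl]-1,2-oxazol-5-yl}acetic acid | CCCc1cc(OC)cc(OC)c1C(=O)c1c(OC)cc(OC)cc1Cc1cc(CC(=O)O)on1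
F0 | step 7 | none | none
F3 | step 5 | 2-(3,5-dimethoxyphenyl)ethanol | COc1cc(CCO)cc(OC)c1
F4 | step 5 | 2-(2-bromo-3,5-dimethoxyphenyl)ethanol | COc1cc(CCO)c(Br)c(OC)c1
F5 | step 5 | 2-{2-[(2,4-dimethoxy-6-propylphenyl)(hydroxy)methyl]-3,5-dimethoxyphenyl}ethanol (racemic) | CCCc1cc(OC)cc(OC)c1C(O)c1c(OC)cc(OC)cc1CCO
F6 | step 5 | (2,4-dimethoxy-6-propylphenyl)[2-(2-hydroxyethyl)-4,6-dimethoxyphenyl]methanone | CCCc1cc(OC)cc(OC)c1C(=O)c1c(OC)cc(OC)cc1CCO
F7 | step 6 | 2-[2-(2,4-dimethoxy-6-propylbenzoyl)-3,5-dimethoxyphenyl]acetic acid | CCCc1cc(OC)cc(OC)c1C(=O)c1c(OC)cc(OC)cc1CC(=O)O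
F8 | step 6 | S-ethyl 2-[2-(2,4-dimethoxy-6-propylbenzoyl)-3,5-dimethoxyphenyl]ethanethioate | CCCc1cc(OC)cc(OC)c1C(=O)c1c(OC)cc(OC)cc1CC(=O)SCC
F9 | step 12 | 2-{3-[2-(2,4-dihydroxy-6-propylbenzoyl)-3,5-dihydroxybenzyl]-1,2-oxazol-5-yl}acetic acid | CCCc1cc(O)cc(O)c1C(=O)c1c(O)cc(O)cc1Cc1cc(CC(=O)O)on1
F10 | step 12 | methyl 2-{3-[2-(2,4-dihydroxy-6-propylbenzoyl)-3,5-dihydroxybenzyl]-1,2-oxazol-5-yl}acetate | CCCc1cc(O)cc(O)c1C(=O)c1c(O)cc(O)cc1Cc1cc(CC(=O)OC)on1
F11 | step 12 | methyl (4Z)-5-amino-6-[2-(2,4-dihydroxy-6-propylbenzoyl)-3,5-dihydroxyphenyl]-3-oxohex-4-enoate | CCCc1cc(O)cc(O)c1C(=O)c1c(O)cc(O)cc1C/C(N)=C/C(=O)CC(=O)OC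
F12 | step 12 | methyl 6-[2-(2,4-dihydroxy-6-propylbenzoyl)-3,5-dihydroxyphenyl]-3,5-dioxohexanoate | CCCc1cc(O)cc(O)c1C(=O)c1c(O)cc(O)cc1CC(=O)CC(=O)CC(=O)OC
A1 | alternative 1 | {2-[2-(tert-butyldimethylsilyloxy)ethyl]-4-hydroxy-6-methoxyphenyl}(4-hydroxy-2-methoxy-6-propylphenyl)methanone | CCCc1cc(O)cc(OC)c1C(=O)c1c(OC)cc(O)cc1CCO[Si](C)(C)C(C)(C)C
A2 | alternative 1 | 1-(tert-butyldimethylsilyloxy)deca-3,6-diyn-5-one | CCCC#CC(=O)C#CCCO[Si](C)(C)C(C)(C)C
A3 | alternative 1 | 1,1-dimethoxy-3-(trimethylsilyloxy)buta-1,3-diene | COC(OC)=CC(=C)O[Si](C)(C)C
A4 | alternative 2 | tert-butyl 2-{2-[2,4-dimethoxy-6-(2-methoxy-2-oxoethyl)benzoyl]-3,5-dimethoxyphenyl}butanoate (racemic) | CCC(C(=O)OC(C)(C)C)c1cc(OC)cc(OC)c1C(=O)c1c(OC)cc(OC)cc1CC(=O)OC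
A5 | alternative 2 | 3,5-dimethoxy-2-(trimethylsilyl)phenyl trifluoromethanesulfonate | COc1cc(OC)c([Si](C)(C)C)c(OS(=O)(=O)C(F)(F)F)c1
A6 | alternative 2 | 1-tert-butyl 5-methyl 2-ethyl-3-oxopentanedioate (racemic) | CCC(C(=O)OC(C)(C)C)C(=O)CC(=O)OC
A7 | alternative 3 | (2,4-dihydroxy-6-methylphenyl)(2,4-dimethoxy-6-propylphenyl)methanone | CCCc1cc(OC)cc(OC)c1C(=O)c1c(O)cc(O)cc1C
A8 | alternative 3 | 2-[2-(2,4-dimethoxy-6-propylphenyl)-2-oxoethyl]-6-methyl-4H-pyran-4-one | CCCc1cc(OC)cc(OC)c1C(=O)Cc1cc(=O)cc(C)o1
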